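**Retrosynthetic overview** (ring A = formyl-bearing benzoate ring, ring B = hexasubstituted arene, ring C = seven-membered depsidone lactone, ring D = five-membered hemiacylal lactone)
1. 30 ⇐ 29 (three allyl groups removed with zerovalent palladium) ⇐ 28 (benzylic bromide + hydrogen fumarate) ⇐ 27 ⇐ 26; the labile hemiacylal centre is fixed late, as an allyl carbonate, by a catalytic dynamic kinetic resolution.
2. 26 ⇐ 24: ring C by acid unmasking and TFAA lactonisation; 24 ⇐ 23 + 7 by SNAr diaryl ether formation.
3. 23 ⇐ 21: ring D is closed by forming the bond from the last unsubstituted carbon of ring B to the lactone carbonyl carbon (aryl iodide → aryllithium → attack on a carbonate).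
4. Enabling feature: the hemiacylal carbon (CH bonded to two oxygens) is attached to ring B directly beside that carbon, so a phenyl carbonate on the hemiacylal oxygen holds its C=O carbon in five-membered (5-exo-trig) reach of an aryl anion there.
5. Ring order: rings A (from 1) and B (from 8) are bought as arenes and substituted; then ring D (step 12), the diaryl ether (step 13), ring C (step 14).

Key step: step 12

Remark on the chemistry: the hemiacylal carbon of a 3-hydroxyphthalide epimerises by ring–chain tautomerism, so it is carried as a racemate, fixed as a carbonate in step 15 and released only in the last step under neutral, base-free conditions.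

**Step 1**
Reactants: 1 4-bromo-2-fluoro-6-methylbenzoic acid
Product: 2 tert-butyl 4-bromo-2-fluoro-6-methylbenzoate
Conditions: tert-butyl 2,2,2-trichloroacetimidate, BF3·OEt2 (cat.), CH2Cl2/cyclohexane, rt
Reagents that add atoms: tert-butyl 2,2,2-trichloroacetimidate, CC(C)(C)OC(=N)C(Cl)(Cl)Cl
Why: Acid-catalysed O-alkylation of the carboxylic acid by the imidate (trichloroacetimidate esterification) runs through the tert-butyl cation and is therefore not hindered by the two ortho substituents.

**Step 2**
Reactants: 2 tert-butyl 4-bromo-2-fluoro-6-methylbenzoate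
Product: 4 tert-butyl 4-bromo-2-fluoro-3-formyl-6-methylbenzoate, via arylmagnesium chloride 3 (not isolated)
Conditions: TMPMgCl·LiCl, THF, −40 °C; DMF, −40 °C to rt; aq. NH4Cl
Reagents that add atoms: N,N-dimethylformamide, CN(C)C=O
Why: Directed magnesiation with the hindered magnesium amide removes the most acidic ring proton (flanked by F and Br) without touching the ester or the benzylic methyl group, and DMF formylates the arylmagnesium.

**Step 3**
Reactants: 4 tert-butyl 4-bromo-2-fluoro-3-formyl-6-methylbenzoate
Product: 6 tert-butyl 2-fluoro-3-formyl-4-hydroxy-6-methylbenzoate, via pinacol boronate 5 (not isolated)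
Conditions: B2pin2, Pd(dppf)Cl2 (cat.), KOAc, 1,4-dioxane, 80 °C; then N-methylmorpholine N-oxide, THF, 50 °C
Reagents that add atoms: N-methylmorpholine N-oxide, C[N+]1([O-])CCOCC1
Why: Miyaura borylation of the aryl bromide followed by amine N-oxide oxidation of the C–B bond gives the phenol without peroxide, which would cause a Dakin reaction of the ortho-formyl phenol.

**Step 4**
Reactants: 6 tert-butyl 2-fluoro-3-formyl-4-hydroxy-6-methylbenzoate
Product: 7 tert-butyl 4-(allyloxy)-2-fluoro-3-formyl-6-methylbenzoate
Conditions: allyl bromide, K2CO3, DMF, 0 °C to rt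
Reagents that add atoms: allyl bromide, C=CCBr
Why: Williamson etherification of the acidic ortho-formyl phenol should be faster at low temperature than intermolecular SNAr of the phenoxide on the activated fluoride.

**Step 5**
Reactants: 8 3,5-dihydroxybenzaldehyde
Product: 9 3,5-bis(methoxymethoxy)benzaldehyde
Conditions: MOMCl, iPr2NEt, CH2Cl2, 0 °C to rt
Reagents that add atoms: chloromethyl methyl ether, COCCl
Why: Standard double O-alkylation of the two equivalent phenols gives the MOM ethers needed as ortho-directing groups.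

**Step 6**
Reactants: 9 3,5-bis(methoxymethoxy)benzaldehyde
Product: 12 4-(hydroxymethyl)-3,5-bis(methoxymethoxy)benzaldehyde, via lithium α-amino alkoxide 10 (not isolated), via aryllithium 11 (not isolated)
Conditions: LiN(CH2CH2)2NMe (from 1-methylpiperazine and n-BuLi), THF, −78 °C; n-BuLi, TMEDA, −40 °C; (CH2O)n, −40 °C to rt; aq. NH4Cl
Reagents that add atoms: formaldehyde (as paraformaldehyde), C=O
Why: In situ protection of the aldehyde as a weakly directing lithium α-amino alkoxide lets the two MOM ethers direct ortho-lithiation to the carbon between them, and the aryllithium adds to formaldehyde.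

**Step 7**
Reactants: 12 4-(hydroxymethyl)-3,5-bis(methoxymethoxy)benzaldehyde
Product: 13 4-{[tert-butyl(diphenyl)silyl]oxymethyl}-3,5-bis(methoxymethoxy)benzaldehyde
Conditions: TBDPSCl, imidazole, DMF, rt
Reagents that add atoms: tert-butyl(chloro)diphenylsilane, CC(C)(C)[Si](Cl)(c1ccccc1)c1ccccc1
Why: Imidazole-promoted silylation of the primary benzylic alcohol gives an ether meant to survive base, fluoride at an aryl silyl ether and short exposure to acid.

**Step 8**
Reactants: 13 4-{[tert-butyl(diphenyl)silyl]oxymethyl}-3,5-bis(methoxymethoxy)benzaldehyde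
Product: 17 4-{[tert-butyl(diphenyl)silyl]oxymethyl}-2-hydroxy-3,5-bis(methoxymethoxy)benzaldehyde, via lithium α-amino alkoxide 14 (not isolated), via aryllithium 15 (not isolated), via dimethyl arylboronate 16 (not isolated)
Conditions: LiN(Me)CH2CH2NMe2 (from the amine and n-BuLi), THF, −20 °C; n-BuLi, −20 °C; B(OMe)3, −78 °C to rt; N-methylmorpholine N-oxide, rt; aq. NH4Cl
Reagents that add atoms: N-methylmorpholine N-oxide, C[N+]1([O-])CCOCC1
Why: The strongly chelating α-amino alkoxide directs lithiation to one of the two equivalent ortho carbons (each also ortho to a MOM ether), and borylation followed by N-oxide oxidation turns C–Li into C–OH without a Dakin reaction.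

**Step 9**
Reactants: 17 4-{[tert-butyl(diphenyl)silyl]oxymethyl}-2-hydroxy-3,5-bis(methoxymethoxy)benzaldehyde
Product: 18 4-{[tert-butyl(diphenyl)silyl]oxymethyl}-2-hydroxy-6-iodo-3,5-bis(methoxymethoxy)benzaldehyde
Conditions: N-iodosuccinimide, MeCN, 0 °C to rt, dark
Reagents that add atoms: N-iodosuccinimide, O=C1CCC(=O)N1I
Why: Electrophilic aromatic iodination can only take the single remaining ring C–H, which is activated by one ortho and one para MOM-oxy group.

**Step 10**
Reactants: 18 4-{[tert-butyl(diphenyl)silyl]oxymethyl}-2-hydroxy-6-iodo-3,5-bis(methoxymethoxy)benzaldehyde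
Product: 19 2-{[tert-butyl(dimethyl)silyl]oxy}-4-{[tert-butyl(diphenyl)silyl]oxymethyl}-6-iodo-3,5-bis(methoxymethoxy)benzaldehyde
Conditions: TBSCl, imidazole, DMF, rt
Reagents that add atoms: tert-butyl(chloro)dimethylsilane, CC(C)(C)[Si](C)(C)Cl
Why: Silylation masks the phenol, which would otherwise attack the carbonate of step 11 or expel the acetal substituent through an ortho-quinone methide.

**Step 11**
Reactants: 19 2-{[tert-butyl(dimethyl)silyl]oxy}-4-{[tert-butyl(diphenyl)silyl]oxymethyl}-6-iodo-3,5-bis(methoxymethoxy)benzaldehyde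
Product: 21 (aryl)[(4-methoxybenzyl)oxy]methyl phenyl carbonate (racemic; aryl = ring of 19), via 1-chloroalkyl carbonate 20 (not isolated)
Conditions: PhOC(O)Cl, pyridine (cat.), CH2Cl2, 0 °C to rt; then 4-methoxybenzyl alcohol, iPr2NEt, −20 °C to rt
Reagents that add atoms: phenyl chloroformate, O=C(Cl)Oc1ccccc1; 4-methoxybenzyl alcohol, COc1ccc(CO)cc1
Why: Pyridine-catalysed insertion of the aldehyde into the C–Cl bond of the chloroformate gives the 1-chloroalkyl carbonate, whose chloride is replaced by the alcohol through the aryl-stabilised oxocarbenium ion (SN1 acetal formation) to give the racemic mixed acetal.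

**Step 12**
Reactants: 21 (aryl)[(4-methoxybenzyl)oxy]methyl phenyl carbonate
Product: 23 rac-3-[(4-methoxybenzyl)oxy]phthalide carrying 4-OTBS, 5,7-bis(MOM-oxy) and 6-CH2OTBDPS, via aryllithium 22 (not isolated)
Conditions: n-BuLi, THF/Et2O, −100 °C to −78 °C; AcOH
Reagents that add atoms: none
Why: Iodine–lithium exchange at −100 °C should be faster than addition of n-BuLi to the carbonate and gives aryllithium 22, whose carbanionic ring carbon is ortho to the carbon that bears the acetal. The carbonyl carbon of the phenyl carbonate on the acetal oxygen is then reached in a 5-exo-trig attack that forms the aryl–C(=O) bond and closes ring D; the closest known reaction is the Parham cyclisation of ortho-halobenzyl carbamates and carbonates to phthalides. The tetrahedral intermediate should expel phenoxide, a far better leaving group than the ring hemiacetal oxygen, so the lactone stays closed instead of opening to a formyl ester. No new stereocentre is formed: the acetal carbon is carried as a racemate and is fixed in step 15. The step needs chemoselectivity (exchange before carbonyl addition, secured by the iodide, the temperature and the flanking MOM ether that coordinates lithium) and site selectivity (only this carbonate is within reach; the two silyl ethers offer no electrophile). It completes the hexasubstituted ring B and delivers the lactone directly at the hemiacylal oxidation level.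

**Step 13**
Reactants: 23 rac-3-[(4-methoxybenzyl)oxy]phthalide fragment; 7 tert-butyl 4-(allyloxy)-2-fluoro-3-formyl-6-methylbenzoate
Product: 24 diaryl ether (racemic)
Conditions: CsF, DMF, rt to 50 °C
Reagents that add atoms: none
Why: Fluoride cleaves only the aryl silyl ether, and the phenoxide displaces the fluoride of 7, which is activated by the ortho formyl and ortho ester groups (desilylative SNAr diaryl ether synthesis).

**Step 14**
Reactants: 24 diaryl ether
Product: 26 racemic depsidone lactol, via seco acid 25 (not isolated)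
Conditions: TFA, anisole, CH2Cl2, 0 °C to rt; evaporate; (CF3CO)2O, toluene, 0 °C to rt; MeOH, then pH 5 buffer
Reagents that add atoms: none
Why: TFA removes the two MOM ethers, the tert-butyl ester and the 4-methoxybenzyl acetal (cations trapped by anisole), and the mixed trifluoroacetic anhydride of the benzoic acid then lactonises onto the only phenol that can reach it through a seven-membered ring (depsidone lactonisation), the hemiacylal hydroxyl being a poor nucleophile that would need an eight-membered ring.

**Step 15**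
Reactants: 26 racemic depsidone lactol
Product: 27 (1S)-bis(allyl carbonate)
Conditions: diallyl dicarbonate, benzotetramisole (10 mol %), iPr2NEt, CHCl3, 0 °C
Reagents that add atoms: diallyl dicarbonate, C=CCOC(=O)OC(=O)OCC=C
Why: Proposed new method: the chiral isothiourea is alkoxycarbonylated by the dicarbonate and should transfer the allyloxycarbonyl group faster to one lactol enantiomer while the enantiomers interconvert through base-mediated ring–chain tautomerism, so the hemiacylal centre is set by the catalyst (used as the enantiomer chosen to give the spatial arrangement of the target, here named S because the carbonate oxygen outranks the lactone oxygen) and the chelated phenol is carbonated as a bystander; the closest known reaction type is the isothiourea- or carbene-catalysed acylative dynamic kinetic resolution of 3-hydroxyphthalides with anhydrides.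

**Step 16**
Reactants: 27 (1S)-bis(allyl carbonate)
Product: 28 (1S)-benzylic bromide
Conditions: Ph3PBr2, CH2Cl2, 0 °C to rt
Reagents that add atoms: triphenylphosphine dibromide, BrP(Br)(c1ccccc1)(c1ccccc1)c1ccccc1
Why: Triphenylphosphine dibromide converts silyl ethers directly into bromides, so no free benzylic alcohol appears beside the aryl carbonate and carbonate migration is avoided.

**Step 17**
Reactants: 28 (1S)-benzylic bromide
Product: 29 (1S)-fumarate half ester
Conditions: fumaric acid (excess), Cs2CO3 (0.5 equiv per acid; gives CsO2CCH=CHCO2H), DMF, 0 °C to rt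
Reagents that add atoms: fumaric acid, OC(=O)/C=C/C(=O)O
Why: SN2 displacement of the primary benzylic bromide by the carboxylate of caesium hydrogen fumarate, used in excess so that only one carboxyl group is alkylated, installs the (E)-half ester without a strongly basic step.

**Step 18**
Reactants: 29 (1S)-fumarate half ester
Product: 30 target CNP0379578.1, (1R)
Conditions: Pd(PPh3)4 (cat.), N-methylaniline, THF, rt, dark
Reagents that add atoms: none
Why: Zerovalent palladium ionises the two allyl carbonates and the allyl aryl ether (Tsuji–Trost deallylation), N-methylaniline traps the allyl groups, and the hemiacylal is released by loss of CO2 from its carbonic half ester in the presence of the free carboxylic acid, so no bond to the stereocentre is broken and no basic step opens the lactol.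

**Compound list** (positions in 26–30 follow salazinic acid numbering: C-1 lactol carbon, 4-OH on ring B, C-5 benzylic CH2, 8-methyl, 10-OH and 11-CHO on ring A)
1 | 4-bromo-2-fluoro-6-methylbenzoic acid | Cc1cc(Br)cc(F)c1C(=O)O | starting material
2 | tert-butyl 4-bromo-2-fluoro-6-methylbenzoate | Cc1cc(Br)cc(F)c1C(=O)OC(C)(C)C | intermediate
3 | [6-bromo-3-(tert-butoxycarbonyl)-2-fluoro-4-methylphenyl]magnesium chloride | Cc1cc(Br)c([Mg]Cl)c(F)c1C(=O)OC(C)(C)C | intermediate (not isolated)
4 | tert-butyl 4-bromo-2-fluoro-3-formyl-6-methylbenzoate | Cc1cc(Br)c(C=O)c(F)c1C(=O)OC(C)(C)C | intermediate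
5 | tert-butyl 2-fluoro-3-formyl-6-methyl-4-(4,4,5,5-tetramethyl-1,3,2-dioxaborolan-2-yl)benzoate | Cc1cc(B2OC(C)(C)C(C)(C)O2)c(C=O)c(F)c1C(=O)OC(C)(C)C | intermediate (not isolated)
6 | tert-butyl 2-fluoro-3-formyl-4-hydroxy-6-methylbenzoate | Cc1cc(O)c(C=O)c(F)c1C(=O)OC(C)(C)C | intermediate
7 | tert-butyl 4-(allyloxy)-2-fluoro-3-formyl-6-methylbenzoate | Cc1cc(OCC=C)c(C=O)c(F)c1C(=O)OC(C)(C)C | intermediate
8 | 3,5-dihydroxybenzaldehyde | O=Cc1cc(O)cc(O)c1 | starting material
9 | 3,5-bis(methoxymethoxy)benzaldehyde | O=Cc1cc(OCOC)cc(OCOC)c1 | intermediate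
10 | lithium [3,5-bis(methoxymethoxy)phenyl](4-methylpiperazin-1-yl)methanolate | [Li]OC(N1CCN(C)CC1)c1cc(OCOC)cc(OCOC)c1 | intermediate (not isolated)
11 | 4-lithio derivative of 10 (lithium between the two MOM ethers) | [Li]OC(N1CCN(C)CC1)c1cc(OCOC)c([Li])c(OCOC)c1 | intermediate (not isolated)
12 | 4-(hydroxymethyl)-3,5-bis(methoxymethoxy)benzaldehyde | O=Cc1cc(OCOC)c(CO)c(OCOC)c1 | intermediate
13 | 4-{[tert-butyl(diphenyl)silyl]oxymethyl}-3,5-bis(methoxymethoxy)benzaldehyde | O=Cc1cc(OCOC)c(CO[Si](c2ccccc2)(c2ccccc2)C(C)(C)C)c(OCOC)c1 | intermediate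
14 | lithium α-amino alkoxide from 13 and LiN(Me)CH2CH2NMe2 | [Li]OC(N(C)CCN(C)C)c1cc(OCOC)c(CO[Si](c2ccccc2)(c2ccccc2)C(C)(C)C)c(OCOC)c1 | intermediate (not isolated)
15 | 2-lithio derivative of 14 | [Li]OC(N(C)CCN(C)C)c1c([Li])c(OCOC)c(CO[Si](c2ccccc2)(c2ccccc2)C(C)(C)C)c(OCOC)c1 | intermediate (not isolated)
16 | dimethyl boronate at C-2 of 14 | COB(OC)c1c(C(O[Li])N(C)CCN(C)C)cc(OCOC)c(CO[Si](c2ccccc2)(c2ccccc2)C(C)(C)C)c1OCOC | intermediate (not isolated)
17 | 4-{[tert-butyl(diphenyl)silyl]oxymethyl}-2-hydroxy-3,5-bis(methoxymethoxy)benzaldehyde | O=Cc1c(O)c(OCOC)c(CO[Si](c2ccccc2)(c2ccccc2)C(C)(C)C)c(OCOC)c1 | intermediate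
18 | 4-{[tert-butyl(diphenyl)silyl]oxymethyl}-2-hydroxy-6-iodo-3,5-bis(methoxymethoxy)benzaldehyde | O=Cc1c(O)c(OCOC)c(CO[Si](c2ccccc2)(c2ccccc2)C(C)(C)C)c(OCOC)c1I | intermediate
19 | 2-{[tert-butyl(dimethyl)silyl]oxy}-4-{[tert-butyl(diphenyl)silyl]oxymethyl}-6-iodo-3,5-bis(methoxymethoxy)benzaldehyde | O=Cc1c(O[Si](C)(C)C(C)(C)C)c(OCOC)c(CO[Si](c2ccccc2)(c2ccccc2)C(C)(C)C)c(OCOC)c1I | intermediate
20 | chloro(aryl)methyl phenyl carbonate, aryl = ring of 19, racemic | O=C(Oc1ccccc1)OC(Cl)c1c(O[Si](C)(C)C(C)(C)C)c(OCOC)c(CO[Si](c2ccccc2)(c2ccccc2)C(C)(C)C)c(OCOC)c1I | intermediate (not isolated)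
21 | (aryl)[(4-methoxybenzyl)oxy]methyl phenyl carbonate, aryl = ring of 19, racemic | O=C(Oc1ccccc1)OC(OCc1ccc(OC)cc1)c1c(O[Si](C)(C)C(C)(C)C)c(OCOC)c(CO[Si](c2ccccc2)(c2ccccc2)C(C)(C)C)c(OCOC)c1I | intermediate
22 | aryllithium from 21 (Li in place of I) | O=C(Oc1ccccc1)OC(OCc1ccc(OC)cc1)c1c(O[Si](C)(C)C(C)(C)C)c(OCOC)c(CO[Si](c2ccccc2)(c2ccccc2)C(C)(C)C)c(OCOC)c1[Li] | intermediate (not isolated)
23 | rac-4-{[tert-butyl(dimethyl)silyl]oxy}-6-{[tert-butyl(diphenyl)silyl]oxymethyl}-3-[(4-methoxybenzyl)oxy]-5,7-bis(methoxymethoxy)-2-benzofuran-1(3H)-one | O=C1OC(OCc2ccc(OC)cc2)c2c(O[Si](C)(C)C(C)(C)C)c(OCOC)c(CO[Si](c3ccccc3)(c3ccccc3)C(C)(C)C)c(OCOC)c12 | intermediate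
24 | tert-butyl 4-(allyloxy)-3-formyl-6-methyl-2-(aryloxy)benzoate, aryloxy = 23 bonded through its C-4 oxygen in place of the silyl group, racemic | Cc1cc(OCC=C)c(C=O)c(Oc2c(OCOC)c(CO[Si](c3ccccc3)(c3ccccc3)C(C)(C)C)c(OCOC)c3C(=O)OC(OCc4ccc(OC)cc4)c23)c1C(=O)OC(C)(C)C | intermediate
25 | seco acid: 24 without the two MOM groups, the tert-butyl ester and the 4-methoxybenzyl group | Cc1cc(OCC=C)c(C=O)c(Oc2c(O)c(CO[Si](c3ccccc3)(c3ccccc3)C(C)(C)C)c(O)c3C(=O)OC(O)c23)c1C(=O)O | intermediate (not isolated)
26 | racemic depsidone lactol: 10-O-allyl, 5-CH2-O-TBDPS, free 4-OH and 1-OH | Cc1cc(OCC=C)c(C=O)c2c1C(=O)Oc1c(CO[Si](c3ccccc3)(c3ccccc3)C(C)(C)C)c(O)c3c(c1O2)C(O)OC3=O | intermediate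
27 | (1S)-1,4-bis[(allyloxy)carbonyloxy] derivative of 26 | Cc1cc(OCC=C)c(C=O)c2c1C(=O)Oc1c(CO[Si](c3ccccc3)(c3ccccc3)C(C)(C)C)c(OC(=O)OCC=C)c3c(c1O2)[C@H](OC(=O)OCC=C)OC3=O | intermediate
28 | (1S)-5-(bromomethyl) analogue of 27 | Cc1cc(OCC=C)c(C=O)c2c1C(=O)Oc1c(CBr)c(OC(=O)OCC=C)c3c(c1O2)[C@H](OC(=O)OCC=C)OC3=O | intermediate
29 | (1S)-5-CH2 (E)-hydrogen fumarate of the 10-O-allyl 1,4-bis(allyl carbonate) | Cc1cc(OCC=C)c(C=O)c2c1C(=O)Oc1c(COC(=O)/C=C/C(=O)O)c(OC(=O)OCC=C)c3c(c1O2)[C@H](OC(=O)OCC=C)OC3=O | intermediate
30 | CNP0379578.1: (1R)-lactol, 5-CH2 (E)-hydrogen fumarate, free 4-OH and 10-OH, 11-CHO, 8-methyl | Cc1cc(O)c(C=O)c2c1C(=O)Oc1c(COC(=O)/C=C/C(=O)O)c(O)c3c(c1O2)[C@H](O)OC3=O | target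

Total step count: 18. Longest linear sequence: 14 steps (8 to 30, steps 5–18); the ring-A branch (1 to 7) has 4 steps.

**Steps most likely to fail**

Step 15 (proposed new method): acyl transfer to the very hindered hemiacylal hydroxyl may be slow or poorly discriminated by the catalyst, or lactol racemisation may not keep pace with carbonate formation. The fallback sets out from 26: allyl chloroformate and pyridine in CH2Cl2 at 0 °C should give the racemic bis(allyl carbonate) F1 without any stereocontrol. Its enantiomers are then separated by preparative chromatography on a chiral stationary phase, and the enantiomer with the target arrangement is 27, where the route is rejoined.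

Step 11: insertion of the doubly ortho-substituted aldehyde into the chloroformate may be incomplete, or the alcohol may be carbonylated instead of forming the acetal. The fallback sets out from 19. Pinnick oxidation (NaClO2, NaH2PO4, 2-methylbut-2-ene, t-BuOH/H2O) gives the benzoic acid F2. Alkylation with 4-methoxybenzyl chloride and K2CO3 in DMF gives the 4-methoxybenzyl ester F3. Reduction with iBu2AlH in CH2Cl2 at −78 °C stops at the aluminium hemiacetal F4, which is trapped in the same flask with pyridine, DMAP and phenyl chloroformate (reductive acylation of an ester). This gives 21, where the route is rejoined.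

Step 12: n-BuLi may add to the carbonate before the exchange is complete, or the tetrahedral intermediate may collapse by ring opening toward a formyl ester. The fallback sets out from 19 and replaces the anionic closure by a palladium-catalysed alkoxycarbonylative cyclisation: Pd(OAc)2, Xantphos, CO (1 atm), 4-methoxybenzyl alcohol and Et3N in toluene at 80 °C. The acylpalladium formed at the iodide is captured by the hemiacetal of the neighbouring aldehyde, which should give the pseudo-ester 23 directly, where the route is rejoined.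

**Further compounds**
F1 | step 15 | racemic 1,4-bis[(allyloxy)carbonyloxy] derivative of 26 | Cc1cc(OCC=C)c(C=O)c2c1C(=O)Oc1c(CO[Si](c3ccccc3)(c3ccccc3)C(C)(C)C)c(OC(=O)OCC=C)c3c(c1O2)C(OC(=O)OCC=C)OC3=O
F2 | step 11 | 2-{[tert-butyl(dimethyl)silyl]oxy}-4-{[tert-butyl(diphenyl)silyl]oxymethyl}-6-iodo-3,5-bis(methoxymethoxy)benzoic acid | OC(=O)c1c(O[Si](C)(C)C(C)(C)C)c(OCOC)c(CO[Si](c2ccccc2)(c2ccccc2)C(C)(C)C)c(OCOC)c1I
F3 | step 11 | 4-methoxybenzyl ester of F2 | COc1ccc(COC(=O)c2c(O[Si](C)(C)C(C)(C)C)c(OCOC)c(CO[Si](c3ccccc3)(c3ccccc3)C(C)(C)C)c(OCOC)c2I)cc1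
F4 | step 11 | diisobutylaluminium hemiacetal from F3 (not isolated) | CC(C)C[Al](CC(C)C)OC(OCc1ccc(OC)cc1)c1c(O[Si](C)(C)C(C)(C)C)c(OCOC)c(CO[Si](c2ccccc2)(c2ccccc2)C(C)(C)C)c(OCOC)c1I
F0 | step 12 | none | none
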